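**Retrosynthetic overview**

- The target is an 8-hydroxy-5-methoxy-1,4-naphthoquinone (ring B = quinone ring C1–C4/C4a/C8a; ring A = oxygenated benzenoid ring C4a–C8a) with an (S)-configured C1' senecioate side chain on C2.
- The route rests on one feature: C1' links aryl carbon C2 of ring B to the C2' methylene, whose other neighbour is alkenyl carbon C3'. This maps onto an aryl nucleophile, a vinylboron C1'–C2' unit and a C3'–C5' alkenyl electrophile, joined in one enantioselective conjunctive coupling that forms C2–C1' and C2'–C3' and sets C1'.
- After the coupling: C–B to C–O oxidation with retention, esterification, and oxidative demethylation to a 2-chloro-5-alkylbenzoquinone.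
- Ring order: ring B is carried from the start as the benzene ring of 1. Ring A is closed last by [4+2] addition of 2-methoxyfuran to the chlorinated C=C, the chlorine placing OMe on C5 and OH on C8.

Key step: step 3

Remark (numbering): naphthoquinone atoms are C1–C8a with the side chain C1'–C5' on C2, OH on C8 and OMe on C5; the target is (S) at C1'.
Remark (assumption): the (Rp,Rp) antipode of the ferrocenyl diphosphine is assumed to deliver (S)-8. If MTPA ester analysis of alcohol 9 shows the (R)-enantiomer, the (Sp,Sp) ligand is used with no other change.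

**Step 1**
Reactants: 1 2-chloro-1,4-dimethoxybenzene
Product: 2 1-bromo-4-chloro-2,5-dimethoxybenzene
Conditions: NBS (1.05 equiv), MeCN, rt; recrystallisation
Reagents that add atoms: N-bromosuccinimide, O=C1CCC(=O)N1Br
Why: Electrophilic aromatic bromination should occur at the free position ortho to one methoxy group and para to chlorine, the most activated and least hindered site, giving the 1,2,4,5-substitution pattern.

**Step 2**
Reactants: 3 isobutyraldehyde
Product: 4 2-methylprop-1-enyl trifluoromethanesulfonate
Conditions: Tf2O (1.1 equiv), 2,6-di-tert-butyl-4-methylpyridine (1.2 equiv), CH2Cl2, 0 °C to reflux; distillation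
Reagents that add atoms: trifluoromethanesulfonic anhydride, O=S(=O)(OS(=O)(=O)C(F)(F)F)C(F)(F)F
Why: O-triflation of the aldehyde followed by loss of the α-proton to the hindered, non-nucleophilic pyridine gives the enol triflate (vinyl triflate synthesis from an enolisable aldehyde), and only one alkene isomer is possible.

**Step 3**
Reactants: 2 1-bromo-4-chloro-2,5-dimethoxybenzene; 5 vinylboronic acid pinacol ester; 4 2-methylprop-1-enyl trifluoromethanesulfonate
Product: 8 (S)-2-[1-(4-chloro-2,5-dimethoxyphenyl)-4-methylpent-3-enyl]-4,4,5,5-tetramethyl-1,3,2-dioxaborolane, via aryllithium 6 (not isolated), via vinylboron ate complex 7 (not isolated)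
Conditions: t-BuLi (2 equiv), Et2O, −78 °C; then 5, −78 °C → rt; evaporate; then NaOSO2CF3 (2 equiv), Pd(OAc)2 (2 mol%), (RP,R′P)-1,1′-bis[bis(4-methoxy-3,5-dimethylphenyl)phosphino]-2,2′-bis[(S)-α-(dimethylamino)benzyl]ferrocene (MandyPhos, 2.4 mol%), 4 (1.1 equiv), degassed THF, 60 °C
Reagents that add atoms: none
Why: Bromine–lithium exchange gives aryllithium 6, which adds to the boron of 5 to give the four-coordinate boronate 7; oxidative addition of triflate 4 to zerovalent palladium gives a cationic divalent alkenylpalladium that π-binds the vinyl group of 7. This induces an anti 1,2-shift of the aryl group from boron to C1' while palladium bonds C2', and reductive elimination then forms C2'–C3'. The closest known reaction type is the palladium/MandyPhos-catalysed enantioselective conjunctive cross-coupling of organolithium-derived vinylboron ate complexes with alkenyl and aryl triflates. No ring is closed. The single new stereocentre C1' is set by the chiral diphosphine, which selects the enantioface of the boron-bound vinyl group. The step needs the metalate shift to outrun direct Suzuki-type transfer (secured by the chelating ferrocenyl ligand and the non-coordinating triflate, with bromide from the exchange sequestered as NaBr) and needs the aryl C–Cl bond to stay intact (an electron-rich aryl chloride should not add oxidatively to this catalyst at 60 °C).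

**Step 4**
Reactants: 8 (S)-2-[1-(4-chloro-2,5-dimethoxyphenyl)-4-methylpent-3-enyl]-4,4,5,5-tetramethyl-1,3,2-dioxaborolane
Product: 9 (S)-1-(4-chloro-2,5-dimethoxyphenyl)-4-methylpent-3-en-1-ol
Conditions: NaBO3·4H2O (5 equiv), THF/H2O (1:1), rt
Reagents that add atoms: sodium perborate tetrahydrate, [Na+].O=BO[O-].O.O.O.O
Why: Peroxide adds to boron and C1' migrates from boron to oxygen with retention (boronate oxidation), so (S)-8 should give (S)-9, while the trisubstituted alkene and the aryl chloride are inert to nucleophilic peroxide.

**Step 5**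
Reactants: 9 (S)-1-(4-chloro-2,5-dimethoxyphenyl)-4-methylpent-3-en-1-ol; 10 3-methylbut-2-enoic acid
Product: 11 (S)-1-(4-chloro-2,5-dimethoxyphenyl)-4-methylpent-3-enyl 3-methylbut-2-enoate
Conditions: 10 (1.5 equiv), DCC (1.5 equiv), DMAP (0.2 equiv), CH2Cl2, 0 °C → rt
Reagents that add atoms: none
Why: Steglich esterification acylates the alcohol oxygen without breaking the C1'–O bond, so the configuration is kept, and the carbodiimide route avoids the ketene pathway that deconjugates senecioyl chloride under amine base.

**Step 6**
Reactants: 11 (S)-1-(4-chloro-2,5-dimethoxyphenyl)-4-methylpent-3-enyl 3-methylbut-2-enoate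
Product: 12 (S)-1-(4-chloro-3,6-dioxocyclohexa-1,4-dien-1-yl)-4-methylpent-3-enyl 3-methylbut-2-enoate
Conditions: (NH4)2Ce(NO3)6 (2.5 equiv), MeCN/H2O (3:1), 0 °C, 10–15 min; used promptly
Reagents that add atoms: water, O
Why: Oxidative demethylation of a para-dimethoxyarene by tetravalent cerium (arene radical cation, water addition, loss of two methanol) should give the 2-chloro-5-alkyl-1,4-benzoquinone, the arene being the most easily oxidised π system so that the isolated alkene and the ester survive a short, cold reaction.

**Step 7**
Reactants: 12 (S)-1-(4-chloro-3,6-dioxocyclohexa-1,4-dien-1-yl)-4-methylpent-3-enyl 3-methylbut-2-enoate; 13 2-methoxyfuran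
Product: 16 (S)-1-(8-hydroxy-5-methoxy-1,4-dioxo-1,4-dihydronaphthalen-2-yl)-4-methylpent-3-enyl 3-methylbut-2-enoate (target), via chloro cycloadduct 14 (not isolated), via oxygen-bridged quinone 15 (not isolated)
Conditions: 13 (3 equiv), NaHCO3 (2 equiv), toluene, 0 °C → rt, dark; then SiO2, CH2Cl2, rt
Reagents that add atoms: none
Why: Proposed new method: the electron-rich furan should add across the chlorinated C=C of 12 in a polarised [4+2] process in which the nucleophilic unsubstituted furan C5 bonds to the chlorine-free quinone carbon (future C8a) and the methoxy-bearing furan C2 bonds to the C–Cl carbon (future C4a), after which loss of HCl restores the quinone (15) and acid-assisted opening of the methoxy-substituted oxygen bridge with proton loss aromatises ring A with OMe on C5 and OH on C8; the closest known reaction types are the regiospecific Diels–Alder/dehydrohalogenation of haloquinones with 1-oxygenated dienes and the cycloaddition of 2-methoxyfuran with arynes and acetylenic esters that opens to 4-methoxyphenols, and the required site selectivity for the chloro alkene over the alkyl-substituted one is secured by the halogen, which activates that C=C and makes the addition irreversible through HCl loss.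

**Compound list**

1 | 2-chloro-1,4-dimethoxybenzene | COc1ccc(OC)c(Cl)c1 | starting material
2 | 1-bromo-4-chloro-2,5-dimethoxybenzene | COc1cc(Cl)c(OC)cc1Br | intermediate
3 | isobutyraldehyde | CC(C)C=O | starting material
4 | 2-methylprop-1-enyl trifluoromethanesulfonate | CC(C)=COS(=O)(=O)C(F)(F)F | intermediate
5 | vinylboronic acid pinacol ester | C=CB1OC(C)(C)C(C)(C)O1 | starting material
6 | 4-chloro-2,5-dimethoxyphenyllithium | [Li]c1cc(OC)c(Cl)cc1OC | intermediate (not isolated)
7 | lithium (4-chloro-2,5-dimethoxyphenyl)(vinyl)(pinacolato)borate | [Li+].C=C[B-]1(c2cc(OC)c(Cl)cc2OC)OC(C)(C)C(C)(C)O1 | intermediate (not isolated)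
8 | (S)-2-[1-(4-chloro-2,5-dimethoxyphenyl)-4-methylpent-3-enyl]-4,4,5,5-tetramethyl-1,3,2-dioxaborolane | COc1cc(Cl)c(OC)cc1[C@H](CC=C(C)C)B1OC(C)(C)C(C)(C)O1 | intermediate
9 | (S)-1-(4-chloro-2,5-dimethoxyphenyl)-4-methylpent-3-en-1-ol | COc1cc(Cl)c(OC)cc1[C@H](CC=C(C)C)O | intermediate
10 | 3-methylbut-2-enoic acid | CC(C)=CC(=O)O | starting material
11 | (S)-1-(4-chloro-2,5-dimethoxyphenyl)-4-methylpent-3-enyl 3-methylbut-2-enoate | COc1cc(Cl)c(OC)cc1[C@H](CC=C(C)C)OC(=O)C=C(C)C | intermediate
12 | (S)-1-(4-chloro-3,6-dioxocyclohexa-1,4-dien-1-yl)-4-methylpent-3-enyl 3-methylbut-2-enoate | O=C1C=C([C@H](CC=C(C)C)OC(=O)C=C(C)C)C(=O)C=C1Cl | intermediate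
13 | 2-methoxyfuran | COc1ccco1 | starting material
14 | 4a-chloro-5-methoxy-5,8-epoxy-4a,5,8,8a-tetrahydronaphthalene-1,4-dione bearing the (S)-side chain on C2 (diastereomer mixture at the ring centres) | O=C1C=C([C@H](CC=C(C)C)OC(=O)C=C(C)C)C(=O)C2C3C=CC(OC)(O3)C12Cl | intermediate (not isolated)
15 | 5-methoxy-5,8-epoxy-5,8-dihydronaphthalene-1,4-dione bearing the (S)-side chain on C2 | O=C1C=C([C@H](CC=C(C)C)OC(=O)C=C(C)C)C(=O)C2=C1C1(OC)C=CC2O1 | intermediate (not isolated)
16 | (S)-1-(8-hydroxy-5-methoxy-1,4-dioxo-1,4-dihydronaphthalen-2-yl)-4-methylpent-3-enyl 3-methylbut-2-enoate | COc1ccc(O)c2c1C(=O)C=C([C@H](CC=C(C)C)OC(=O)C=C(C)C)C2=O | target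

Total step count: 7
Longest linear sequence: 6 steps (steps 1, 3, 4, 5, 6, 7 from compound 1; step 2 is a one-step side branch)

**Steps most likely to fail**

1. Step 7 (proposed new method).
 - What may go wrong: the furan may react as a carbon nucleophile, adding through C5 and then re-aromatising by proton loss (substitutive arylation of the quinone) instead of closing the ring. The cycloaddition may revert before HCl is lost. Liberated acid may decompose the furan. Addition may occur at the alkyl-substituted C=C.
 - Fallback (known haloquinone Diels–Alder with an oxygenated cyclohexa-1,3-diene, dehydrohalogenation and ethylene extrusion): it sets out from 12 and returns at 16.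
 - Diene: Birch reduction of 1,4-dimethoxybenzene (Li, NH3, t-BuOH) would give 1,4-dimethoxycyclohexa-1,4-diene F1. Partial hydrolysis with aqueous oxalic acid would give 4-methoxycyclohex-3-en-1-one F2. Enolisation with LiN(SiMe3)2 and O-acetylation with Ac2O would give 4-methoxycyclohexa-1,3-dien-1-yl acetate F3.
 - Annulation: heating 12 with F3 in toluene at 60–80 °C should give the bicyclo[2.2.2]octene adduct F4. The acetoxy-bearing terminus is the more nucleophilic one (it is activated by the methoxy donor at the far end) and should bond to the chlorine-free carbon.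
 - Aromatisation: dehydrochlorination over NaHCO3 would give the ethano-bridged quinone F5. Heating in xylene at about 130 °C should expel ethylene to give the 8-acetoxy-5-methoxy-1,4-naphthoquinone F6.
 - Return: brief K2CO3/MeOH at 0 °C should cleave the aryl acetate faster than the hindered conjugated ester, giving 16. A carbocyclic diene cannot re-aromatise, so the substitutive pathway is closed.

2. Step 3 (key step).
 - What may go wrong: direct Suzuki-type transfer of the aryl or vinyl group to palladium instead of the metalate shift; catalyst inhibition by residual bromide; slow migration of the ortho-methoxy aryl group; weak enantioface discrimination; protodeboronation of the benzylic boronate.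
 - Fallback (carbonyl addition and reagent-controlled asymmetric reduction): it sets out from 2 (through aryllithium 6) and returns at 9.
 - 4-Methylpent-3-enoic acid is converted (EDC, MeNHOMe·HCl, i-Pr2NEt) into N-methoxy-N,4-dimethylpent-3-enamide F7.
 - Addition of 6 at −78 °C would give 1-(4-chloro-2,5-dimethoxyphenyl)-4-methylpent-3-en-1-one F8.
 - Reduction with (−)-B-chlorodiisopinocampheylborane in THF at −25 °C (aryl as the large group) should give (S)-9.

3. Step 6.
 - What may go wrong: ionisation or hydrolysis of the benzylic senecioate in the acidic oxidising medium; competing oxidation of the trisubstituted alkene; oxidative biaryl coupling; incomplete oxidation of the chlorine-deactivated ring.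
 - Fallback (electrochemical bisketalisation before acylation, then non-oxidative unmasking): it sets out from 9 and returns at 12.
 - Anodic oxidation of 9 (carbon anode, 1% KOH in MeOH, 0 °C, undivided cell) would give (S)-1-(4-chloro-3,3,6,6-tetramethoxycyclohexa-1,4-dien-1-yl)-4-methylpent-3-en-1-ol F9.
 - Steglich esterification with 10 would give its 3-methylbut-2-enoate F10.
 - Hydrolysis of both ketals with dilute aqueous acid (TsOH, acetone/H2O) should release quinone 12.

**Further compounds**

F1 | step 7 | 1,4-dimethoxycyclohexa-1,4-diene | COC1=CCC(OC)=CC1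
F2 | step 7 | 4-methoxycyclohex-3-en-1-one | COC1=CCC(=O)CC1
F3 | step 7 | 4-methoxycyclohexa-1,3-dien-1-yl acetate | COC1=CC=C(OC(C)=O)CC1
F4 | step 7 | 8-acetoxy-4a-chloro-5-methoxy-5,8-ethano-4a,5,8,8a-tetrahydronaphthalene-1,4-dione bearing the (S)-side chain on C2 | O=C1C=C([C@H](CC=C(C)C)OC(=O)C=C(C)C)C(=O)C2C3(OC(C)=O)C=CC(OC)(CC3)C12Cl
F5 | step 7 | 8-acetoxy-5-methoxy-5,8-ethano-5,8-dihydronaphthalene-1,4-dione bearing the (S)-side chain on C2 | O=C1C=C([C@H](CC=C(C)C)OC(=O)C=C(C)C)C(=O)C2=C1C1(OC)C=CC2(OC(C)=O)CC1
F6 | step 7 | (S)-1-(8-acetoxy-5-methoxy-1,4-dioxo-1,4-dihydronaphthalen-2-yl)-4-methylpent-3-enyl 3-methylbut-2-enoate | COc1ccc(OC(C)=O)c2c1C(=O)C=C([C@H](CC=C(C)C)OC(=O)C=C(C)C)C2=O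
F7 | step 3 | N-methoxy-N,4-dimethylpent-3-enamide | CON(C)C(=O)CC=C(C)C
F8 | step 3 | 1-(4-chloro-2,5-dimethoxyphenyl)-4-methylpent-3-en-1-one | COc1cc(Cl)c(OC)cc1C(=O)CC=C(C)C
F9 | step 6 | (S)-1-(4-chloro-3,3,6,6-tetramethoxycyclohexa-1,4-dien-1-yl)-4-methylpent-3-en-1-ol | COC1(OC)C=C(Cl)C(OC)(OC)C=C1[C@H](CC=C(C)C)O
F10 | step 6 | (S)-1-(4-chloro-3,3,6,6-tetramethoxycyclohexa-1,4-dien-1-yl)-4-methylpent-3-enyl 3-methylbut-2-enoate | COC1(OC)C=C(Cl)C(OC)(OC)C=C1[C@H](CC=C(C)C)OC(=O)C=C(C)C
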